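**Retrosynthetic overview**
1. Target 19 ⇐ hepta-MOM ether 18 (one global deprotection).
2. Cyclohexene ring (formed last) ⇐ Claisen [3,3] rearrangement of the 2-isopropenyl-3,4-dihydro-2H-pyran 17, which trades the ring O–C2 bond for the C4–C5 bond of the cyclohexene; 17 ⇐ acetal 15 + isopropenyl nucleophile 16.
3. Dihydropyran ring ⇐ enantioselective inverse-electron-demand oxa-Diels–Alder reaction (one C–O and one C–C bond) of 2'-hydroxychalcone 5 with flavonyl enol ether 14; it joins the flavonyl-CH to the aryl-CH and sets both of these stereocentres.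
4. 14 ⇐ Suzuki coupling of 8-iodoflavone 12; the flavone pyranone ring (formed first) ⇐ rhodium-catalysed C–H/C–O annulation of iodosalicylaldehyde 11 with alkyne 8.
5. Ring order: pyranone, then dihydropyran (temporary), then cyclohexene; everything comes from 1, 3, 7, 9, 13 and 16.

Assumption: the SMILES is taken as drawn, i.e. the flavonyl-bearing carbon is bonded to the aryl-bearing carbon and the aroyl-bearing carbon to the ring CH2, all-trans, (1R,5S,6S) in cyclohexenyl numbering (C1 flavonyl, C2=C3(Me), C4H2, C5 aroyl, C6 aryl). This is the regioisomer of the usual chalcone/dehydroprenyl adduct, so a direct all-carbon Diels–Alder union is not used.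

Abbreviations used in names: MOM = CH2OCH3. ArB = 2,4-bis(methoxymethoxy)phenyl. ArK = 2-hydroxy-4-(methoxymethoxy)phenyl. Fl = 2-[2,4-bis(methoxymethoxy)phenyl]-5,7-bis(methoxymethoxy)-3-(3-methylbut-2-en-1-yl)-4-oxo-4H-chromen-8-yl.

**Route**

Step 1
Reactants: 1 2,4-dihydroxybenzaldehyde
Product: 2 2,4-bis(methoxymethoxy)benzaldehyde
Conditions: MOMCl (3 equiv), K2CO3, acetone, reflux
Reagents that add atoms: chloromethyl methyl ether, COCCl
Why: Williamson-type O-alkylation (MOM acetal protection) of both phenols, with excess reagent and heat overcoming the hydrogen-bonded ortho OH.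

Step 2
Reactants: 3 1-(2,4-dihydroxyphenyl)ethan-1-one
Product: 4 1-[2-hydroxy-4-(methoxymethoxy)phenyl]ethan-1-one
Conditions: MOMCl (1.1 equiv), K2CO3, acetone, rt
Reagents that add atoms: chloromethyl methyl ether, COCCl
Why: Selective O-alkylation of the free para OH; the ortho OH is hydrogen-bonded to the ketone, stays unreacted and is kept as the later boron-binding site.

Step 3
Reactants: 4 1-[2-hydroxy-4-(methoxymethoxy)phenyl]ethan-1-one; 2 2,4-bis(methoxymethoxy)benzaldehyde
Product: 5 (E)-3-ArB-1-ArK-prop-2-en-1-one (2'-hydroxychalcone)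
Conditions: KOH (aq.), EtOH, rt
Reagents that add atoms: none
Why: Claisen–Schmidt aldol condensation gives the (E)-enone, and MOM ethers are stable to hydroxide.

Step 4
Reactants: 2 2,4-bis(methoxymethoxy)benzaldehyde
Product: 6 1-ethynyl-2,4-bis(methoxymethoxy)benzene
Conditions: dimethyl (1-diazo-2-oxopropyl)phosphonate, K2CO3, MeOH, rt
Reagents that add atoms: dimethyl (1-diazo-2-oxopropyl)phosphonate, COP(=O)(OC)C(=[N+]=[N-])C(C)=O
Why: Seyferth–Gilbert homologation in its Ohira–Bestmann form converts the aldehyde into the terminal alkyne under mild carbonate conditions.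

Step 5
Reactants: 6 1-ethynyl-2,4-bis(methoxymethoxy)benzene; 7 1-bromo-3-methylbut-2-ene (prenyl bromide)
Product: 8 2,4-bis(methoxymethoxy)-1-(5-methylhex-4-en-1-yn-1-yl)benzene
Conditions: CuI (10 mol%), NaI (10 mol%), K2CO3, DMF, rt
Reagents that add atoms: none
Why: Copper-acetylide alkylation of the allylic bromide at its primary carbon (SN2) gives the skipped enyne that carries the future C3 prenyl group.

Step 6
Reactants: 9 2,4,6-trihydroxybenzaldehyde
Product: 10 2-hydroxy-4,6-bis(methoxymethoxy)benzaldehyde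
Conditions: MOMCl (2.2 equiv), K2CO3, acetone, rt
Reagents that add atoms: chloromethyl methyl ether, COCCl
Why: O-alkylation protects two phenols, and one ortho OH stays free because it is hydrogen-bonded to the aldehyde (the two ortho OH groups are equivalent, so there is no regiochemical issue).

Step 7
Reactants: 10 2-hydroxy-4,6-bis(methoxymethoxy)benzaldehyde
Product: 11 2-hydroxy-3-iodo-4,6-bis(methoxymethoxy)benzaldehyde
Conditions: NIS (1.05 equiv), DMF, 0 °C
Reagents that add atoms: N-iodosuccinimide, O=C1CCC(=O)N1I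
Why: Electrophilic aromatic iodination goes ortho to the free phenol, as known for the 2-hydroxy-4,6-dialkoxy aryl carbonyl series, the other open position being shielded by two MOM ethers.

Step 8
Reactants: 11 2-hydroxy-3-iodo-4,6-bis(methoxymethoxy)benzaldehyde; 8 2,4-bis(methoxymethoxy)-1-(5-methylhex-4-en-1-yn-1-yl)benzene
Product: 12 2-ArB-8-iodo-5,7-bis(methoxymethoxy)-3-(3-methylbut-2-en-1-yl)-4H-chromen-4-one
Conditions: [RhCl(cod)]2 (2 mol%), C5H2Ph4 (8 mol%), Cu(OAc)2·H2O (2.1 equiv), o-xylene, 130 °C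
Reagents that add atoms: none
Why: Rhodium-catalysed oxidative annulation of a salicylaldehyde with an internal alkyne (phenol-directed aldehyde C–H activation, alkyne insertion with the aryl-bearing carbon on rhodium, C–O reductive elimination) closes the pyranone with aryl at C2 and prenyl at C3; the only free OH lies between CHO and iodine, so iodine must end at C8.

Step 9
Reactants: 12 2-ArB-8-iodo-5,7-bis(methoxymethoxy)-3-(3-methylbut-2-en-1-yl)-4H-chromen-4-one; 13 2-[(E)-2-ethoxyethenyl]-4,4,5,5-tetramethyl-1,3,2-dioxaborolane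
Product: 14 Fl-CH=CH-OEt, i.e. 2-ArB-8-[(E)-2-ethoxyethenyl]-5,7-bis(methoxymethoxy)-3-(3-methylbut-2-en-1-yl)-4H-chromen-4-one
Conditions: Pd(OAc)2 (5 mol%), SPhos (10 mol%), K3PO4, dioxane/H2O, 80 °C
Reagents that add atoms: none
Why: Suzuki–Miyaura coupling of the hindered aryl iodide with retention of the (E)-alkene geometry gives a geometrically pure enol ether whose nucleophilic carbon is the one attached to the flavone.

Step 10
Reactants: 14 Fl-CH=CH-OEt (E); 5 (E)-3-ArB-1-ArK-prop-2-en-1-one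
Product: 15 (2S,3R,4R)-2-ethoxy-3-Fl-4-ArB-6-ArK-3,4-dihydro-2H-pyran
Conditions: B(OPh)3 (20 mol%), (R)-VANOL (20 mol%), 5 Å MS, PhCF3, 0 °C to rt
Reagents that add atoms: none
Why: Proposed new method: the VANOL borate that chelates 2'-hydroxychalcones through phenolate and carbonyl oxygen (known to drive their all-carbon Diels–Alder reactions) is used to turn chalcone 5 into a chiral 1-oxadiene for an inverse-electron-demand oxa-Diels–Alder reaction with the β-aryl enol ether 14, in which the flavonyl-bearing enol ether carbon attacks the chalcone β-carbon on the face left open by the ligand, the dative B–O(carbonyl) bond opens and the carbonyl oxygen closes on the oxocarbenium carbon (new C–O bond), the endo-alkoxy transition state with the (E)-enol ether giving the 2,3-trans-3,4-trans acetal and thereby setting C3 and C4 (later C1 and C6 of the cyclohexene); closest known reactions are the chiral-borate-promoted Diels–Alder reaction of 2'-hydroxychalcones with dienes and the Lewis-acid-catalysed oxa-Diels–Alder reaction of enones with enol ethers.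

Step 11
Reactants: 15 (2S,3R,4R)-2-ethoxy-3-Fl-4-ArB-6-ArK-3,4-dihydro-2H-pyran; 16 potassium trifluoro(prop-1-en-2-yl)borate
Product: 18 2-ArB-8-[(1R,5S,6S)-6-ArB-5-(ArK-carbonyl)-3-methylcyclohex-2-en-1-yl]-5,7-bis(methoxymethoxy)-3-(3-methylbut-2-en-1-yl)-4H-chromen-4-one, via 2-isopropenyl-dihydropyran 17 (not isolated)
Conditions: 16 (2 equiv), BF3·OEt2 (2 equiv), CH2Cl2/MeCN, −40 to 0 °C; NaHCO3 work-up; then PhMe, 150 °C (sealed tube)
Reagents that add atoms: none
Why: BF3-promoted substitution of the anomeric ethoxy group by the alkenyltrifluoroborate (oxocarbenium ion, nucleophile entering trans to the C3 aryl group) is followed by a thermal Claisen [3,3] rearrangement through the ring-enforced boat, in which the isopropenyl CH2 bonds to the enol ether carbon on the face it occupies, so the C–O bond is exchanged for the last ring C–C bond, the aryl ketone is released and the new C5 stereocentre is trans to the C6 aryl group (this α-keto centre is also the thermodynamic one).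

Step 12
Reactants: 18 2-ArB-8-[(1R,5S,6S)-6-ArB-5-(ArK-carbonyl)-3-methylcyclohex-2-en-1-yl]-5,7-bis(methoxymethoxy)-3-(3-methylbut-2-en-1-yl)-4H-chromen-4-one
Product: 19 8-[(1R,5S,6S)-5-(2,4-dihydroxybenzoyl)-6-(2,4-dihydroxyphenyl)-3-methylcyclohex-2-en-1-yl]-2-(2,4-dihydroxyphenyl)-5,7-dihydroxy-3-(3-methylbut-2-en-1-yl)-4H-chromen-4-one
Conditions: HCl (2 M aq.), MeOH/THF, 40 °C
Reagents that add atoms: none
Why: Acid-catalysed acetal exchange removes all seven MOM groups without touching the three stereocentres, and the low temperature is chosen to avoid acid cyclisation of the prenyl group onto a neighbouring phenol.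

**Compound list**
1 | 2,4-dihydroxybenzaldehyde | O=Cc1ccc(O)cc1O | starting material
2 | 2,4-bis(methoxymethoxy)benzaldehyde | O=Cc1ccc(OCOC)cc1OCOC | intermediate
3 | 1-(2,4-dihydroxyphenyl)ethan-1-one | CC(=O)c1ccc(O)cc1O | starting material
4 | 1-[2-hydroxy-4-(methoxymethoxy)phenyl]ethan-1-one | CC(=O)c1ccc(OCOC)cc1O | intermediate
5 | (E)-3-[2,4-bis(methoxymethoxy)phenyl]-1-[2-hydroxy-4-(methoxymethoxy)phenyl]prop-2-en-1-one | O=C(/C=C/c1ccc(OCOC)cc1OCOC)c1ccc(OCOC)cc1O | intermediate
6 | 1-ethynyl-2,4-bis(methoxymethoxy)benzene | C#Cc1ccc(OCOC)cc1OCOC | intermediate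
7 | 1-bromo-3-methylbut-2-ene | CC(C)=CCBr | starting material
8 | 2,4-bis(methoxymethoxy)-1-(5-methylhex-4-en-1-yn-1-yl)benzene | CC(C)=CCC#Cc1ccc(OCOC)cc1OCOC | intermediate
9 | 2,4,6-trihydroxybenzaldehyde | O=Cc1c(O)cc(O)cc1O | starting material
10 | 2-hydroxy-4,6-bis(methoxymethoxy)benzaldehyde | O=Cc1c(O)cc(OCOC)cc1OCOC | intermediate
11 | 2-hydroxy-3-iodo-4,6-bis(methoxymethoxy)benzaldehyde | O=Cc1c(O)c(I)c(OCOC)cc1OCOC | intermediate
12 | 2-[2,4-bis(methoxymethoxy)phenyl]-8-iodo-5,7-bis(methoxymethoxy)-3-(3-methylbut-2-en-1-yl)-4H-chromen-4-one | CC(C)=CCc1c(-c2ccc(OCOC)cc2OCOC)oc2c(I)c(OCOC)cc(OCOC)c2c1=O | intermediate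
13 | 2-[(E)-2-ethoxyethenyl]-4,4,5,5-tetramethyl-1,3,2-dioxaborolane | CCO/C=C/B1OC(C)(C)C(C)(C)O1 | starting material
14 | 2-[2,4-bis(methoxymethoxy)phenyl]-8-[(E)-2-ethoxyethenyl]-5,7-bis(methoxymethoxy)-3-(3-methylbut-2-en-1-yl)-4H-chromen-4-one | CC(C)=CCc1c(-c2ccc(OCOC)cc2OCOC)oc2c(/C=C/OCC)c(OCOC)cc(OCOC)c2c1=O | intermediate
15 | 8-[(2S,3R,4R)-4-[2,4-bis(methoxymethoxy)phenyl]-2-ethoxy-6-[2-hydroxy-4-(methoxymethoxy)phenyl]-3,4-dihydro-2H-pyran-3-yl]-2-[2,4-bis(methoxymethoxy)phenyl]-5,7-bis(methoxymethoxy)-3-(3-methylbut-2-en-1-yl)-4H-chromen-4-one | CC(C)=CCc1c(-c2ccc(OCOC)cc2OCOC)oc2c([C@@H]3[C@@H](OCC)OC(c4ccc(OCOC)cc4O)=C[C@H]3c3ccc(OCOC)cc3OCOC)c(OCOC)cc(OCOC)c2c1=O | intermediate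
16 | potassium trifluoro(prop-1-en-2-yl)borate | [K+].CC(=C)[B-](F)(F)F | starting material
17 | 8-[(2S,3R,4S)-4-[2,4-bis(methoxymethoxy)phenyl]-6-[2-hydroxy-4-(methoxymethoxy)phenyl]-2-(prop-1-en-2-yl)-3,4-dihydro-2H-pyran-3-yl]-2-[2,4-bis(methoxymethoxy)phenyl]-5,7-bis(methoxymethoxy)-3-(3-methylbut-2-en-1-yl)-4H-chromen-4-one | CC(C)=CCc1c(-c2ccc(OCOC)cc2OCOC)oc2c([C@@H]3[C@@H](C(C)=C)OC(c4ccc(OCOC)cc4O)=C[C@H]3c3ccc(OCOC)cc3OCOC)c(OCOC)cc(OCOC)c2c1=O | intermediate
18 | 8-[(1R,5S,6S)-6-[2,4-bis(methoxymethoxy)phenyl]-5-[2-hydroxy-4-(methoxymethoxy)benzoyl]-3-methylcyclohex-2-en-1-yl]-2-[2,4-bis(methoxymethoxy)phenyl]-5,7-bis(methoxymethoxy)-3-(3-methylbut-2-en-1-yl)-4H-chromen-4-one | CC(C)=CCc1c(-c2ccc(OCOC)cc2OCOC)oc2c([C@@H]3C=C(C)C[C@H](C(=O)c4ccc(OCOC)cc4O)[C@H]3c3ccc(OCOC)cc3OCOC)c(OCOC)cc(OCOC)c2c1=O | intermediate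
19 | 8-[(1R,5S,6S)-5-(2,4-dihydroxybenzoyl)-6-(2,4-dihydroxyphenyl)-3-methylcyclohex-2-en-1-yl]-2-(2,4-dihydroxyphenyl)-5,7-dihydroxy-3-(3-methylbut-2-en-1-yl)-4H-chromen-4-one | CC(C)=CCc1c(-c2ccc(O)cc2O)oc2c([C@@H]3C=C(C)C[C@H](C(=O)c4ccc(O)cc4O)[C@H]3c3ccc(O)cc3O)c(O)cc(O)c2c1=O | target

**Totals**
Total step count: 12. Longest linear sequence: 8 steps (steps 1, 4, 5, 8, 9, 10, 11, 12).

**Three steps most likely to fail**

Step 10 (the proposed oxa-Diels–Alder reaction). The bond is made between two hindered aryl-bearing carbons. The borate may instead stop at an open-chain Michael adduct or give a cyclobutane, may turn over poorly, and the facial sense of the (R)-ligand in this new mode is unproven and must be confirmed. Fallback with known chemistry: it sets out from 14 and 5. An achiral lanthanide catalyst, Yb(fod)3 (10 mol%) in ClCH2CH2Cl at 60 °C, is used for the same inverse-demand oxa-Diels–Alder reaction, which is established for enones and enol ethers. It gives the endo acetal as a racemate, that is 15 together with its mirror image, the (2R,3S,4S)-acetal F1. Preparative chiral SFC separates the two, and the route is rejoined at 15.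

Step 11 (anomeric substitution and Claisen rearrangement). BF3·OEt2 may ionise aryl MOM ethers or the enol ether, the trifluoroborate may add slowly, and heating may cause cycloreversion.

Step 8 (rhodium annulation). The iodine sits next to the directing OH, the skipped enyne can isomerise at 130 °C, and decarbonylation to a benzofuran is a known side path. Fallback by the classical Baker–Venkataraman route: it sets out from 11 and 2. MeMgBr (2.2 equiv, THF, 0 °C) adds to 11 to give the benzylic alcohol F2, and MnO2 (CH2Cl2) oxidises it to the methyl ketone F3. Aldehyde 2 is oxidised (NaClO2, NaH2PO4, 2-methylbut-2-ene, t-BuOH/H2O) to the benzoic acid F4. EDC·HCl/DMAP joins F3 and F4 to the aryl ester F5. KOtBu in THF induces the acyl shift to the 1,3-diketone F6. Prenyl bromide 7 with K2CO3 in acetone C-alkylates it to the 2-prenyl-1,3-diketone F7. PPTS (cat.) in toluene at 80 °C cyclodehydrates F7, and the route is rejoined at 12.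

**Further compounds**
F1 | step 10 | 8-[(2R,3S,4S)-4-[2,4-bis(methoxymethoxy)phenyl]-2-ethoxy-6-[2-hydroxy-4-(methoxymethoxy)phenyl]-3,4-dihydro-2H-pyran-3-yl]-2-[2,4-bis(methoxymethoxy)phenyl]-5,7-bis(methoxymethoxy)-3-(3-methylbut-2-en-1-yl)-4H-chromen-4-one | CC(C)=CCc1c(-c2ccc(OCOC)cc2OCOC)oc2c([C@H]3[C@H](OCC)OC(c4ccc(OCOC)cc4O)=C[C@@H]3c3ccc(OCOC)cc3OCOC)c(OCOC)cc(OCOC)c2c1=O
F2 | step 8 | 2-(1-hydroxyethyl)-6-iodo-3,5-bis(methoxymethoxy)phenol (racemic) | CC(O)c1c(O)c(I)c(OCOC)cc1OCOC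
F3 | step 8 | 1-[2-hydroxy-3-iodo-4,6-bis(methoxymethoxy)phenyl]ethan-1-one | CC(=O)c1c(O)c(I)c(OCOC)cc1OCOC
F4 | step 8 | 2,4-bis(methoxymethoxy)benzoic acid | OC(=O)c1ccc(OCOC)cc1OCOC
F5 | step 8 | 2-acetyl-6-iodo-3,5-bis(methoxymethoxy)phenyl 2,4-bis(methoxymethoxy)benzoate | CC(=O)c1c(OC(=O)c2ccc(OCOC)cc2OCOC)c(I)c(OCOC)cc1OCOC
F6 | step 8 | 1-[2,4-bis(methoxymethoxy)phenyl]-3-[2-hydroxy-3-iodo-4,6-bis(methoxymethoxy)phenyl]propane-1,3-dione | O=C(CC(=O)c1ccc(OCOC)cc1OCOC)c1c(O)c(I)c(OCOC)cc1OCOC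
F7 | step 8 | 1-[2,4-bis(methoxymethoxy)phenyl]-3-[2-hydroxy-3-iodo-4,6-bis(methoxymethoxy)phenyl]-2-(3-methylbut-2-en-1-yl)propane-1,3-dione (racemic) | CC(C)=CCC(C(=O)c1ccc(OCOC)cc1OCOC)C(=O)c1c(O)c(I)c(OCOC)cc1OCOC
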